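**Plan**

Retrosynthesis (locants: C1 carries the 4‑hydroxyphenyl ring, C2 the 3,5‑dihydroxyphenyl ring, C3 the carbinol side chain, C7a is the ring‑fusion carbon at C1): the O‑benzyl‑type groups come off last; before that the C2–aryl bond is cut, then ring bond C1–C7a, then the exocyclic C3–carbinol bond, then C2–C3.
Forward: enolate benzylation joins C2 to C3 in a 1,3‑diarylpropan‑1‑one; its enol carbamate is lithiated at C3 and united with the aryl aldehyde; acid then closes the five‑membered ring (C1 onto C7a) to an indene; hydroboration and arylation at C2 complete the indane.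
Enabling feature: C1–C2–C3 is a ketone homoenolate in disguise. C1 bears an aryl group and is bonded to C7a, a resorcinol‑ring carbon ortho to one and para to the other ring oxygen, so C1 can be carried as an aryl ketone (masked as an enol carbamate) and closed onto C7a by Friedel–Crafts reaction after C3, its benzylic γ‑carbon, has served as the nucleophile.
Stereochemistry: C3 and the carbinol carbon arise together, anti, from (−)‑sparteine‑directed lithiation and a chair transition state; C1 follows from syn hydroboration opposite the C3 side chain; C2 from radical arylation opposite both neighbours.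

Key step: step 4

Assumption: in step 4 (−)‑sparteine is taken to give the (3R,4S) series; if the diamine induces the opposite sense, commercially available (+)‑sparteine is used in its place and nothing else changes.

**Route**

Step 1
Reactants: 1 1‑[4‑(benzyloxy)phenyl]ethan‑1‑one; 2 1,3‑bis(benzyloxy)‑5‑(bromomethyl)benzene
Product: 3 1‑[4‑(benzyloxy)phenyl]‑3‑[3,5‑bis(benzyloxy)phenyl]propan‑1‑one
Conditions: LiN(SiMe3)2, THF, −78 °C to 0 °C (slight excess of 1)
Reagents that add atoms: none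
Why: The kinetic lithium enolate of the aryl methyl ketone should be alkylated by the benzylic bromide (SN2 enolate alkylation), forming the future C2–C3 bond; no stereocentre is formed.

Step 2
Reactants: 3 1‑[4‑(benzyloxy)phenyl]‑3‑[3,5‑bis(benzyloxy)phenyl]propan‑1‑one
Product: 4 (Z)‑1‑[4‑(benzyloxy)phenyl]‑3‑[3,5‑bis(benzyloxy)phenyl]prop‑1‑en‑1‑yl N,N‑diisopropylcarbamate
Conditions: KN(SiMe3)2, THF, −78 °C; iPr2NCOCl, DMPU, −78 °C to rt
Reagents that add atoms: N,N‑diisopropylcarbamoyl chloride CC(C)N(C(C)C)C(Cl)=O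
Why: The potassium enolate of an aryl alkyl ketone is Z and should be acylated on oxygen by the hindered carbamoyl chloride (enolate O‑carbamoylation); the enol carbamate is the masked ketone, acidifies the γ‑CH2 and later binds lithium and titanium.

Step 3
Reactants: 5 4‑hydroxybenzaldehyde
Product: 6 benzyl 4‑formylphenyl carbonate
Conditions: CbzCl, Et3N, CH2Cl2, 0 °C
Reagents that add atoms: benzyl chloroformate O=C(Cl)OCc1ccccc1
Why: O‑acylation of the phenol by a chloroformate; the carbonate is an electron‑withdrawing, hydrogenolysable phenol protecting group that should keep the adjacent benzylic carbinol from ionising in the acid of step 5.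

Step 4
Reactants: 4 (Z)‑1‑[4‑(benzyloxy)phenyl]‑3‑[3,5‑bis(benzyloxy)phenyl]prop‑1‑en‑1‑yl N,N‑diisopropylcarbamate; 6 benzyl 4‑formylphenyl carbonate
Product: 9 (1Z,3R,4S)‑1‑[4‑(benzyloxy)phenyl]‑3‑[3,5‑bis(benzyloxy)phenyl]‑4‑(4‑{[(benzyloxy)carbonyl]oxy}phenyl)‑4‑hydroxybut‑1‑en‑1‑yl N,N‑diisopropylcarbamate, via sparteine‑complexed allyllithium 7 (not isolated), via allyltitanium triisopropoxide 8 (not isolated)
Conditions: n‑BuLi, (−)‑sparteine, toluene, −78 °C; ClTi(OiPr)3, −78 °C; then 6, −78 °C to −40 °C; aq. NH4Cl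
Reagents that add atoms: none
Why: n‑BuLi/(−)‑sparteine should remove one of the two enantiotopic benzylic, allylic γ‑protons at C3 to give the carbamate‑chelated 1‑oxyallyllithium 7, which ClTi(OiPr)3 converts with inversion into the allyltitanium 8 bound at the oxygen‑bearing carbon C1; 8 adds to the aldehyde through its γ‑carbon C3 (SE2′) in a closed six‑membered Zimmerman–Traxler chair, forming the C3–C4 bond and regenerating a Z enol carbamate. The closest known reaction type is the sparteine‑mediated lithiation–titanation homoaldol reaction of 1‑aryl‑1‑alkenyl N,N‑diisopropylcarbamates (ketone homoenolate equivalents) with aldehydes; no ring is closed in this step. The configuration at C3 is controlled by the diamine, whose choice of γ‑proton fixes the configuration of the metal‑bearing carbon, and this is relayed suprafacially across the allyl unit to C3. The carbinol carbon C4 is controlled by the chair, in which the aldehyde aryl group is equatorial and the C3 aryl group occupies the exo (E) position of the allyl unit, giving the anti (3R,4S) relationship. The step needs γ‑ over α‑attack and aldehyde over carbonate selectivity: chelation by the carbamoyl oxygen holds titanium at C1 so that only C3 is offered to the aldehyde, and the weakly nucleophilic titanium reagent should not touch the carbonate at −78 °C.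

Step 5
Reactants: 9 (1Z,3R,4S)‑1‑[4‑(benzyloxy)phenyl]‑3‑[3,5‑bis(benzyloxy)phenyl]‑4‑(4‑{[(benzyloxy)carbonyl]oxy}phenyl)‑4‑hydroxybut‑1‑en‑1‑yl N,N‑diisopropylcarbamate
Product: 11 benzyl 4‑[(S)‑{(1R)‑4,6‑bis(benzyloxy)‑3‑[4‑(benzyloxy)phenyl]‑1H‑inden‑1‑yl}(hydroxy)methyl]phenyl carbonate, via 1‑carbamoyloxyindane 10 (not isolated)
Conditions: MsOH (2 equiv), CH2Cl2 (dilute), −20 °C to 0 °C; aq. NaHCO3
Reagents that add atoms: none
Why: Protonation of the enol carbamate at C2 gives an aryl‑ and oxygen‑stabilised cation at C1 that should be attacked by the ring carbon ortho to one and para to the other benzyloxy group (intramolecular Friedel–Crafts alkylation, 5‑membered ring), after which loss of diisopropylcarbamic acid and of a C2 proton gives the conjugated indene (cyclodehydration of a masked 3‑arylpropyl aryl ketone); the carbonate‑deactivated ring keeps the secondary carbinol from ionising and neither stereocentre is touched.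

Step 6
Reactants: 11 benzyl 4‑[(S)‑{(1R)‑4,6‑bis(benzyloxy)‑3‑[4‑(benzyloxy)phenyl]‑1H‑inden‑1‑yl}(hydroxy)methyl]phenyl carbonate
Product: 13 potassium {(1R,2S,3R)‑4,6‑bis(benzyloxy)‑3‑[4‑(benzyloxy)phenyl]‑1‑[(S)‑(4‑{[(benzyloxy)carbonyl]oxy}phenyl)(hydroxy)methyl]‑2,3‑dihydro‑1H‑inden‑2‑yl}trifluoroborate, via dimethyl boronate 12 (not isolated)
Conditions: BH3·SMe2 (3 equiv), THF, 0 °C to rt; MeOH, then concentrate; aq. KHF2, MeOH, rt
Reagents that add atoms: borane–dimethyl sulfide [BH3-][S+](C)C; potassium hydrogen difluoride [K+].[F-].F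
Why: Syn hydroboration of the trisubstituted styrene‑type alkene should place boron at the less substituted C2 and hydrogen at C1 from the face opposite the C3 side chain, which sets C1 (aryl cis to the side chain) and C2; excess borane favours the monoalkylborane, which methanol and KHF2 convert into the trifluoroborate.

Step 7
Reactants: 13 potassium {(1R,2S,3R)‑4,6‑bis(benzyloxy)‑3‑[4‑(benzyloxy)phenyl]‑1‑[(S)‑(4‑{[(benzyloxy)carbonyl]oxy}phenyl)(hydroxy)methyl]‑2,3‑dihydro‑1H‑inden‑2‑yl}trifluoroborate; 14 1,3‑bis(benzyloxy)‑5‑bromobenzene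
Product: 15 benzyl 4‑[(S)‑{(1R,2S,3R)‑4,6‑bis(benzyloxy)‑3‑[4‑(benzyloxy)phenyl]‑2‑[3,5‑bis(benzyloxy)phenyl]‑2,3‑dihydro‑1H‑inden‑1‑yl}(hydroxy)methyl]phenyl carbonate
Conditions: [Ir{dF(CF3)ppy}2(bpy)]PF6 (cat.), NiCl2(dme) (cat.), 4,4′‑di‑tert‑butyl‑2,2′‑bipyridine, 2,6‑lutidine, dioxane, blue LEDs, rt
Reagents that add atoms: none
Why: Nickel/photoredox dual‑catalytic cross‑coupling of a secondary alkyltrifluoroborate with an aryl bromide: single‑electron oxidation gives the C2 radical, which the aryl nickel species should capture and couple on the face opposite both flanking groups (the C1 aryl and the C3 side chain are cis to each other), so the new aryl group ends trans to both whatever the boron configuration; the non‑nucleophilic base spares the carbonate.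

Step 8
Reactants: 15 benzyl 4‑[(S)‑{(1R,2S,3R)‑4,6‑bis(benzyloxy)‑3‑[4‑(benzyloxy)phenyl]‑2‑[3,5‑bis(benzyloxy)phenyl]‑2,3‑dihydro‑1H‑inden‑1‑yl}(hydroxy)methyl]phenyl carbonate
Product: 16 (1R,2S,3R)‑2‑(3,5‑dihydroxyphenyl)‑1‑[(S)‑hydroxy(4‑hydroxyphenyl)methyl]‑3‑(4‑hydroxyphenyl)‑2,3‑dihydro‑1H‑indene‑4,6‑diol
Conditions: H2 (1 atm), 10% Pd/C, EtOAc–MeOH, rt, stopped at the calculated uptake
Reagents that add atoms: none
Why: Hydrogenolysis of the five benzyl aryl ethers and of the benzyl carbonate (which decarboxylates to the phenol) under neutral conditions, which normally spare secondary benzylic alcohols; no stereocentre is affected.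

**Compound list**

1 | 1‑[4‑(benzyloxy)phenyl]ethan‑1‑one | CC(=O)c1ccc(OCc2ccccc2)cc1 | starting material
2 | 1,3‑bis(benzyloxy)‑5‑(bromomethyl)benzene | BrCc1cc(OCc2ccccc2)cc(OCc2ccccc2)c1 | starting material
3 | 1‑[4‑(benzyloxy)phenyl]‑3‑[3,5‑bis(benzyloxy)phenyl]propan‑1‑one | O=C(CCc1cc(OCc2ccccc2)cc(OCc2ccccc2)c1)c1ccc(OCc2ccccc2)cc1 | intermediate
4 | (Z)‑1‑[4‑(benzyloxy)phenyl]‑3‑[3,5‑bis(benzyloxy)phenyl]prop‑1‑en‑1‑yl N,N‑diisopropylcarbamate | CC(C)N(C(C)C)C(=O)O/C(=C\Cc1cc(OCc2ccccc2)cc(OCc2ccccc2)c1)c1ccc(OCc2ccccc2)cc1 | intermediate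
5 | 4‑hydroxybenzaldehyde | O=Cc1ccc(O)cc1 | starting material
6 | benzyl 4‑formylphenyl carbonate | O=Cc1ccc(OC(=O)OCc2ccccc2)cc1 | intermediate
7 | (E)‑1‑[4‑(benzyloxy)phenyl]‑3‑[3,5‑bis(benzyloxy)phenyl]‑1‑(diisopropylcarbamoyloxy)allyllithium, (−)‑sparteine complex (diamine not drawn; lithium on the face opposite to that later taken by titanium) | [Li][C@@](OC(=O)N(C(C)C)C(C)C)(c1ccc(OCc2ccccc2)cc1)/C=C/c1cc(OCc2ccccc2)cc(OCc2ccccc2)c1 | intermediate (not isolated)
8 | (S,E)‑{1‑[4‑(benzyloxy)phenyl]‑3‑[3,5‑bis(benzyloxy)phenyl]‑1‑(diisopropylcarbamoyloxy)allyl}titanium triisopropoxide | CC(C)O[Ti](OC(C)C)(OC(C)C)[C@](OC(=O)N(C(C)C)C(C)C)(c1ccc(OCc2ccccc2)cc1)/C=C/c1cc(OCc2ccccc2)cc(OCc2ccccc2)c1 | intermediate (not isolated)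
9 | (1Z,3R,4S)‑1‑[4‑(benzyloxy)phenyl]‑3‑[3,5‑bis(benzyloxy)phenyl]‑4‑(4‑{[(benzyloxy)carbonyl]oxy}phenyl)‑4‑hydroxybut‑1‑en‑1‑yl N,N‑diisopropylcarbamate | CC(C)N(C(C)C)C(=O)O/C(=C\[C@@H]([C@H](O)c1ccc(OC(=O)OCc2ccccc2)cc1)c1cc(OCc2ccccc2)cc(OCc2ccccc2)c1)c1ccc(OCc2ccccc2)cc1 | intermediate
10 | (3R)‑5,7‑bis(benzyloxy)‑1‑[4‑(benzyloxy)phenyl]‑3‑[(S)‑(4‑{[(benzyloxy)carbonyl]oxy}phenyl)(hydroxy)methyl]‑2,3‑dihydro‑1H‑inden‑1‑yl N,N‑diisopropylcarbamate (either configuration at C1) | CC(C)N(C(C)C)C(=O)OC1(c3ccc(OCc4ccccc4)cc3)C[C@@H]([C@H](O)c3ccc(OC(=O)OCc4ccccc4)cc3)c2cc(OCc3ccccc3)cc(OCc3ccccc3)c21 | intermediate (not isolated)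
11 | benzyl 4‑[(S)‑{(1R)‑4,6‑bis(benzyloxy)‑3‑[4‑(benzyloxy)phenyl]‑1H‑inden‑1‑yl}(hydroxy)methyl]phenyl carbonate | C1(c3ccc(OCc4ccccc4)cc3)=C[C@@H]([C@H](O)c3ccc(OC(=O)OCc4ccccc4)cc3)c2cc(OCc3ccccc3)cc(OCc3ccccc3)c21 | intermediate
12 | dimethyl {(1R,2S,3R)‑4,6‑bis(benzyloxy)‑3‑[4‑(benzyloxy)phenyl]‑1‑[(S)‑(4‑{[(benzyloxy)carbonyl]oxy}phenyl)(hydroxy)methyl]‑2,3‑dihydro‑1H‑inden‑2‑yl}boronate | C(c1ccccc1)Oc1ccc([C@@H]2c3c(OCc4ccccc4)cc(OCc4ccccc4)cc3[C@H]([C@H](O)c3ccc(OC(=O)OCc4ccccc4)cc3)[C@H]2B(OC)OC)cc1 | intermediate (not isolated)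
13 | potassium {(1R,2S,3R)‑4,6‑bis(benzyloxy)‑3‑[4‑(benzyloxy)phenyl]‑1‑[(S)‑(4‑{[(benzyloxy)carbonyl]oxy}phenyl)(hydroxy)methyl]‑2,3‑dihydro‑1H‑inden‑2‑yl}trifluoroborate | C(c1ccccc1)Oc1ccc([C@@H]2c3c(OCc4ccccc4)cc(OCc4ccccc4)cc3[C@H]([C@H](O)c3ccc(OC(=O)OCc4ccccc4)cc3)[C@H]2[B-](F)(F)F)cc1.[K+] | intermediate
14 | 1,3‑bis(benzyloxy)‑5‑bromobenzene | Brc1cc(OCc2ccccc2)cc(OCc2ccccc2)c1 | starting material
15 | benzyl 4‑[(S)‑{(1R,2S,3R)‑4,6‑bis(benzyloxy)‑3‑[4‑(benzyloxy)phenyl]‑2‑[3,5‑bis(benzyloxy)phenyl]‑2,3‑dihydro‑1H‑inden‑1‑yl}(hydroxy)methyl]phenyl carbonate | C(c1ccccc1)Oc1ccc([C@@H]2c3c(OCc4ccccc4)cc(OCc4ccccc4)cc3[C@H]([C@H](O)c3ccc(OC(=O)OCc4ccccc4)cc3)[C@H]2c2cc(OCc3ccccc3)cc(OCc3ccccc3)c2)cc1 | intermediate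
16 | (1R,2S,3R)‑2‑(3,5‑dihydroxyphenyl)‑1‑[(S)‑hydroxy(4‑hydroxyphenyl)methyl]‑3‑(4‑hydroxyphenyl)‑2,3‑dihydro‑1H‑indene‑4,6‑diol | Oc1ccc([C@@H]2c3c(O)cc(O)cc3[C@H]([C@H](O)c3ccc(O)cc3)[C@H]2c2cc(O)cc(O)c2)cc1 | target

**Step count and risks**

Total steps: 8. Longest linear sequence: 7 (steps 1, 2, 4, 5, 6, 7, 8).

Step 4. The lithiated 1,3‑diarylallyl carbamate may be configurationally labile, or may react at its oxygen‑bearing end, so that enantiomeric purity or γ‑regioselectivity is lost. Fallback: chirality is taken from a propargylic stereocentre and transferred through an allenylmetal reagent. It sets out from 6. Commercial 3,5‑bis(benzyloxy)benzaldehyde and 1‑(benzyloxy)‑4‑ethynylbenzene are joined by a zinc‑mediated enantioselective alkynylation (Me2Zn, chiral dinuclear zinc prolinol‑phenoxide catalyst, toluene; ligand enantiomer chosen for the R alcohol) to give (R)‑1‑[3,5‑bis(benzyloxy)phenyl]‑3‑[4‑(benzyloxy)phenyl]prop‑2‑yn‑1‑ol F1. MsCl, Et3N, CH2Cl2, −78 °C should give (R)‑1‑[3,5‑bis(benzyloxy)phenyl]‑3‑[4‑(benzyloxy)phenyl]prop‑2‑yn‑1‑yl methanesulfonate F2, used at once. Pd(OAc)2/PPh3 (cat.) and InI in THF–HMPA should turn F2 into an allenylindium reagent (anti SN2′ attack of zerovalent palladium, then transmetalation). This adds to 6 through a cyclic SE2′ transition state, with overall inversion at the propargylic carbon, to give the anti adduct (1S,2S)‑4‑[4‑(benzyloxy)phenyl]‑2‑[3,5‑bis(benzyloxy)phenyl]‑1‑(4‑{[(benzyloxy)carbonyl]oxy}phenyl)but‑3‑yn‑1‑ol F3. Gold‑catalysed hydration (Ph3PAuNTf2, wet dioxane; 5‑endo‑dig oxyauration by the carbinol oxygen directs the carbonyl to the aryl‑bearing alkyne carbon) should give (3R,4S)‑1‑[4‑(benzyloxy)phenyl]‑3‑[3,5‑bis(benzyloxy)phenyl]‑4‑(4‑{[(benzyloxy)carbonyl]oxy}phenyl)‑4‑hydroxybutan‑1‑one F4. Under the conditions of step 5, F4 cyclises and dehydrates to 11, where the route is rejoined.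

Step 5. Under the acid needed for ring closure the secondary benzylic carbinol may ionise, or the electron‑rich indene may oligomerise by cationic addition. Fallback: the C1–C7a bond is made with reversed polarity (aryl metal onto ketone), so no strong acid meets the indene. It sets out from 9. Solvolysis of the enol carbamate (MsOH, MeOH–H2O, 0 °C) gives the 4‑hydroxy ketone F4 described above. N‑Iodosuccinimide (MeCN, 0 °C) should iodinate the most electron‑rich ring ortho to the side chain to give (3R,4S)‑1‑[4‑(benzyloxy)phenyl]‑3‑[3,5‑bis(benzyloxy)‑2‑iodophenyl]‑4‑(4‑{[(benzyloxy)carbonyl]oxy}phenyl)‑4‑hydroxybutan‑1‑one F5. CrCl2 with catalytic NiCl2 in DMF (intramolecular Nozaki–Hiyama–Kishi addition of the aryl iodide to the ketone) should close the five‑membered ring to benzyl 4‑[(S)‑{(1R)‑4,6‑bis(benzyloxy)‑3‑[4‑(benzyloxy)phenyl]‑3‑hydroxy‑2,3‑dihydro‑1H‑inden‑1‑yl}(hydroxy)methyl]phenyl carbonate F6 (either configuration at the tertiary carbinol). Gentle dehydration of the tertiary diaryl carbinol (pyridinium p‑toluenesulfonate, cat., benzene, 50 °C) gives 11, where the route is rejoined.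

Step 7. Capture of the hindered secondary radical by nickel may be slower than hydrogen abstraction (net protodeboronation) or β‑hydride chain walking. Fallback: boron is bypassed by a reductive Heck reaction. It sets out from 11, which is treated with commercial 1,3‑bis(benzyloxy)‑5‑iodobenzene, Pd(OAc)2, HCO2Na and Bu4NCl in DMF at 60 °C. The aryl palladium iodide should add syn across C1=C2 from the face opposite the C3 side chain, with the aryl group going to C2. The tertiary benzylic palladium at C1 has no syn β‑hydrogen and is reduced by formate with retention, which gives 15 directly, where the route is rejoined; no new compound is made.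

**Further compounds**

F1 | step 4 | (R)‑1‑[3,5‑bis(benzyloxy)phenyl]‑3‑[4‑(benzyloxy)phenyl]prop‑2‑yn‑1‑ol | c1c(OCc2ccccc2)cc(OCc2ccccc2)cc1[C@@H](O)C#Cc1ccc(OCc2ccccc2)cc1
F2 | step 4 | (R)‑1‑[3,5‑bis(benzyloxy)phenyl]‑3‑[4‑(benzyloxy)phenyl]prop‑2‑yn‑1‑yl methanesulfonate | c1c(OCc2ccccc2)cc(OCc2ccccc2)cc1[C@@H](OS(C)(=O)=O)C#Cc1ccc(OCc2ccccc2)cc1
F3 | step 4 | (1S,2S)‑4‑[4‑(benzyloxy)phenyl]‑2‑[3,5‑bis(benzyloxy)phenyl]‑1‑(4‑{[(benzyloxy)carbonyl]oxy}phenyl)but‑3‑yn‑1‑ol | c1c(OCc2ccccc2)cc(OCc2ccccc2)cc1[C@H]([C@H](O)c1ccc(OC(=O)OCc2ccccc2)cc1)C#Cc1ccc(OCc2ccccc2)cc1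
F4 | step 4 | (3R,4S)‑1‑[4‑(benzyloxy)phenyl]‑3‑[3,5‑bis(benzyloxy)phenyl]‑4‑(4‑{[(benzyloxy)carbonyl]oxy}phenyl)‑4‑hydroxybutan‑1‑one | O=C(C[C@@H]([C@H](O)c1ccc(OC(=O)OCc2ccccc2)cc1)c1cc(OCc2ccccc2)cc(OCc2ccccc2)c1)c1ccc(OCc2ccccc2)cc1
F5 | step 5 | (3R,4S)‑1‑[4‑(benzyloxy)phenyl]‑3‑[3,5‑bis(benzyloxy)‑2‑iodophenyl]‑4‑(4‑{[(benzyloxy)carbonyl]oxy}phenyl)‑4‑hydroxybutan‑1‑one | O=C(C[C@@H]([C@H](O)c1ccc(OC(=O)OCc2ccccc2)cc1)c1c(I)c(OCc2ccccc2)cc(OCc2ccccc2)c1)c1ccc(OCc2ccccc2)cc1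
F6 | step 5 | benzyl 4‑[(S)‑{(1R)‑4,6‑bis(benzyloxy)‑3‑[4‑(benzyloxy)phenyl]‑3‑hydroxy‑2,3‑dihydro‑1H‑inden‑1‑yl}(hydroxy)methyl]phenyl carbonate | OC1(c3ccc(OCc4ccccc4)cc3)C[C@@H]([C@H](O)c3ccc(OC(=O)OCc4ccccc4)cc3)c2cc(OCc3ccccc3)cc(OCc3ccccc3)c21
F0 | step 7 | none | none
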